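**Strategy.** Everything rests on disconnecting the bond between the spiro carbon, which is C2 of the dihydrofuran ring and carries the ring oxygen, and the neighbouring quaternary carbon of the cyclohexane (methyl and propanoate chain). Because an oxygen-bearing furan carbon sits directly on that quaternary centre, the six-membered ring can be grown from a 1-(benzofuran-2-yl)cyclopentanol: acid protonates C3, the quaternary carbon shifts to the C2 oxocarbenium ion, and the spiro centre, the vicinal fully substituted pair and the ring ketone arise in one operation. The precursor is a benzyl-protected atrarate-derived benzofuran carrying an enantioenriched 1-hydroxycyclopentyl group; the benzene ring is enlarged to the tropone afterwards.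

Key step: step 8

The ferrocenyl diphosphine is defined as the enantiomer that delivers the isopropenyl group so as to give the (3R) enolate 4; one calibration run settles the choice.

**Step 1**
Reactants: 1 2-methylcyclopent-2-en-1-one; 2 isopropenylmagnesium bromide; 3 benzyl acrylate
Product: 5 benzyl 3-[(1R,5R)-1-methyl-2-oxo-5-(prop-1-en-2-yl)cyclopentyl]propanoate, via bromomagnesium enolate 4 (not isolated)
Conditions: CuBr·SMe2 (5 mol %), 1-[2-(diphenylphosphino)ferrocenyl]ethyldicyclohexylphosphine (Josiphos, 6 mol %, enantiomer giving (3R)-4), t-BuOMe, −78 °C; then 3, THF, −78 → −30 °C; aq. NH4Cl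
Reagents that add atoms: isopropenylmagnesium bromide 2, C=C(C)[Mg]Br; benzyl acrylate 3, C=CC(=O)OCc1ccccc1
Why: Copper-catalysed asymmetric conjugate addition of the Grignard reagent sets the isopropenyl-bearing carbon under ligand control, and the resulting magnesium enolate undergoes Michael addition to the acrylate at its methyl-bearing carbon on the face opposite the isopropenyl group, so the quaternary centre forms by substrate control with the chain trans and the methyl cis to isopropenyl.

**Step 2**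
Reactants: 5 benzyl 3-[(1R,5R)-1-methyl-2-oxo-5-(prop-1-en-2-yl)cyclopentyl]propanoate; 6 dioxygen
Product: 7 benzyl 3-[(1R,2S)-2-(2-hydroxypropan-2-yl)-1-methyl-5-oxocyclopentyl]propanoate
Conditions: Co(acac)2 (cat.), PhSiH3, O2 (1 atm), THF, rt; then aq. Na2S2O3
Reagents that add atoms: dioxygen 6, O=O
Why: Mukaiyama hydration (cobalt-hydride hydrogen-atom transfer, O2 capture of the tertiary radical, reduction of the peroxide) adds water in the Markovnikov sense to the 1,1-disubstituted alkene and spares ketone and ester; no stereocentre is formed.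

**Step 3**
Reactants: 7 benzyl 3-[(1R,2S)-2-(2-hydroxypropan-2-yl)-1-methyl-5-oxocyclopentyl]propanoate; 8 triethylsilyl trifluoromethanesulfonate
Product: 9 benzyl 3-[(1R,5S)-1-methyl-2-oxo-5-{2-[(triethylsilyl)oxy]propan-2-yl}cyclopentyl]propanoate
Conditions: TESOTf, 2,6-lutidine, CH2Cl2, −78 → 0 °C
Reagents that add atoms: triethylsilyl trifluoromethanesulfonate 8, CC[Si](CC)(CC)OS(=O)(=O)C(F)(F)F
Why: A silyl triflate with a hindered pyridine base silylates the hindered tertiary alcohol at low temperature without enolizing the ketone, and the ether shields the alcohol from the organometallic, acid and carbene steps that follow.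

**Step 4**
Reactants: 9 benzyl 3-[(1R,5S)-1-methyl-2-oxo-5-{2-[(triethylsilyl)oxy]propan-2-yl}cyclopentyl]propanoate; 10 ethynylmagnesium bromide
Product: 11 benzyl 3-[(1R,2S,5S)-2-ethynyl-2-hydroxy-1-methyl-5-{2-[(triethylsilyl)oxy]propan-2-yl}cyclopentyl]propanoate (hydroxyl cis to the ring methyl and to the silyloxypropyl group)
Conditions: 10 (3 equiv), LaCl3·2LiCl (1 equiv), THF, −20 → 0 °C; aq. NH4Cl
Reagents that add atoms: ethynylmagnesium bromide 10, C#C[Mg]Br
Why: Chemoselective 1,2-addition of the small alkynyl Grignard reagent to the ketone (lanthanum chloride activation suppresses enolization and ester attack) from the face opposite the silyloxypropyl group should place the hydroxyl cis to it, a centre that is erased again in step 8.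

**Step 5**
Reactants: 12 methyl atrarate (methyl 2,4-dihydroxy-3,6-dimethylbenzoate); 13 N-iodosuccinimide
Product: 14 methyl 2,4-dihydroxy-5-iodo-3,6-dimethylbenzoate
Conditions: NIS, MeCN, 0 °C → rt
Reagents that add atoms: N-iodosuccinimide 13, O=C1CCC(=O)N1I
Why: Electrophilic aromatic iodination occurs at the single unsubstituted ring carbon, which is ortho to the 4-hydroxyl and para to the 2-hydroxyl.

**Step 6**
Reactants: 11 benzyl 3-[(1R,2S,5S)-2-ethynyl-2-hydroxy-1-methyl-5-{2-[(triethylsilyl)oxy]propan-2-yl}cyclopentyl]propanoate; 14 methyl 2,4-dihydroxy-5-iodo-3,6-dimethylbenzoate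
Product: 16 methyl 2-[(1R,2R,3S)-2-[3-(benzyloxy)-3-oxopropyl]-1-hydroxy-2-methyl-3-{2-[(triethylsilyl)oxy]propan-2-yl}cyclopentyl]-6-hydroxy-4,7-dimethyl-1-benzofuran-5-carboxylate, via ortho-alkynylphenol 15 (not isolated)
Conditions: Pd(PPh3)2Cl2 (5 mol %), CuI (10 mol %), Et3N, DMF (degassed), rt → 65 °C
Reagents that add atoms: none
Why: Sonogashira coupling of the aryl iodide with the terminal alkyne is followed in the same flask by copper-assisted 5-endo-dig addition of the ortho hydroxyl to the alkyne (benzofuran heteroannulation); only the 4-hydroxyl is ortho to the alkyne and the three stereocentres are untouched.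

**Step 7**
Reactants: 16 methyl 2-[(1R,2R,3S)-2-[3-(benzyloxy)-3-oxopropyl]-1-hydroxy-2-methyl-3-{2-[(triethylsilyl)oxy]propan-2-yl}cyclopentyl]-6-hydroxy-4,7-dimethyl-1-benzofuran-5-carboxylate; 17 benzyl bromide
Product: 18 methyl 6-(benzyloxy)-2-[(1R,2R,3S)-2-[3-(benzyloxy)-3-oxopropyl]-1-hydroxy-2-methyl-3-{2-[(triethylsilyl)oxy]propan-2-yl}cyclopentyl]-4,7-dimethyl-1-benzofuran-5-carboxylate
Conditions: BnBr, K2CO3, DMF, 45 °C
Reagents that add atoms: benzyl bromide 17, BrCc1ccccc1
Why: Williamson etherification of the only phenol (hydrogen-bonded to the ester, hence warm DMF) proceeds while carbonate leaves the tertiary alcohol protonated, so it is neither benzylated nor lactonized.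

**Step 8**
Reactants: 18 methyl 6-(benzyloxy)-2-[(1R,2R,3S)-2-[3-(benzyloxy)-3-oxopropyl]-1-hydroxy-2-methyl-3-{2-[(triethylsilyl)oxy]propan-2-yl}cyclopentyl]-4,7-dimethyl-1-benzofuran-5-carboxylate
Product: 19 methyl (2R,2'R,3'S)-6-(benzyloxy)-2'-[3-(benzyloxy)-3-oxopropyl]-2',4,7-trimethyl-6'-oxo-3'-{2-[(triethylsilyl)oxy]propan-2-yl}-3H-spiro[1-benzofuran-2,1'-cyclohexane]-5-carboxylate (C3 methylene cis to the 2'-methyl, O1 cis to the chain)
Conditions: (1S)-(+)-10-camphorsulfonic acid (1.0 equiv), PhMe (anhydrous), 45 °C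
Reagents that add atoms: none
Why: The sulfonic acid protonates the benzofuran at C3, which turns C2 into an oxocarbenium ion next to the tertiary carbinol, and the ring bond of the cyclopentanol that lies antiperiplanar to the empty orbital shifts its quaternary carbon to that cation while the hydroxyl oxygen becomes the ketone, a protio-semipinacol rearrangement of the kind established for 1-heteroaryl and 1-alkenyl cycloalkanols. The six-membered carbocycle is closed by this 1,2-alkyl shift, a five-to-six ring enlargement through a three-centre transition state and not an end-on cyclization, which forges the bond between the spiro carbon and the quaternary carbon with retention at the latter. The new spiro stereocentre is set by the substrate: in the chair-like transition state the CH2–aryl edge of the heterocycle takes the equatorial site on the face of the quaternary methyl, away from the ring CH that carries the bulky silyloxypropyl group, and the small ring oxygen takes the axial site on the face of the propanoate chain. The step needs migration of the quaternary carbon in preference to the ring CH2, which the higher migratory aptitude of the more substituted carbon provides, and it needs C3 protonation in preference to ionization of the carbinol or loss of the silyl group, which a non-polar, non-nucleophilic solvent favours because ionization requires charge separation whereas proton transfer and shift proceed within a tight ion pair. Benzyl ester, benzyl ether, silyl ether and aryl methyl ester are inert to the anhydrous acid.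

**Step 9**
Reactants: 19 methyl (2R,2'R,3'S)-6-(benzyloxy)-2'-[3-(benzyloxy)-3-oxopropyl]-2',4,7-trimethyl-6'-oxo-3'-{2-[(triethylsilyl)oxy]propan-2-yl}-3H-spiro[1-benzofuran-2,1'-cyclohexane]-5-carboxylate; 20 methyltriphenylphosphonium bromide
Product: 21 methyl (2S,2'R,3'S)-6-(benzyloxy)-2'-[3-(benzyloxy)-3-oxopropyl]-2',4,7-trimethyl-6'-methylidene-3'-{2-[(triethylsilyl)oxy]propan-2-yl}-3H-spiro[1-benzofuran-2,1'-cyclohexane]-5-carboxylate (same spatial arrangement at C2; the descriptor changes with the priorities)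
Conditions: Ph3PCH3Br, KHMDS, THF, 0 °C; then 19, 0 → 50 °C
Reagents that add atoms: methyltriphenylphosphonium bromide 20, C[P+](c1ccccc1)(c1ccccc1)c1ccccc1.[Br-]
Why: Wittig methylenation with the alkoxide-free ylide converts the ketone, which is hindered on one side only and far more electrophilic than the benzyl ester or the di-ortho-substituted aryl ester; enolization is possible only towards C5', so no stereocentre is at risk.

**Step 10**
Reactants: 21 methyl (2S,2'R,3'S)-6-(benzyloxy)-2'-[3-(benzyloxy)-3-oxopropyl]-2',4,7-trimethyl-6'-methylidene-3'-{2-[(triethylsilyl)oxy]propan-2-yl}-3H-spiro[1-benzofuran-2,1'-cyclohexane]-5-carboxylate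
Product: 22 methyl (2S,2'R,3'S,6'S)-6-(benzyloxy)-2'-[3-(benzyloxy)-3-oxopropyl]-2',4,6',7-tetramethyl-3'-{2-[(triethylsilyl)oxy]propan-2-yl}-3H-spiro[1-benzofuran-2,1'-cyclohexane]-5-carboxylate
Conditions: Mn(dpm)3 (10 mol %), PhSiH3, t-BuOOH, i-PrOH, rt
Reagents that add atoms: none
Why: Metal-hydride hydrogen-atom-transfer hydrogenation gives a tertiary cyclohexyl radical that should be reduced from the axial direction, so the new methyl takes the equatorial position (6'S) and avoids the 1,3-diaxial clash with the axial 2'-methyl that the other epimer would suffer; the benzyl groups survive, unlike under H2/Pd.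

**Step 11**
Reactants: 22 methyl (2S,2'R,3'S,6'S)-6-(benzyloxy)-2'-[3-(benzyloxy)-3-oxopropyl]-2',4,6',7-tetramethyl-3'-{2-[(triethylsilyl)oxy]propan-2-yl}-3H-spiro[1-benzofuran-2,1'-cyclohexane]-5-carboxylate
Product: 23 3-[(2S,2'R,3'S,6'S)-6-hydroxy-5-(methoxycarbonyl)-2',4,6',7-tetramethyl-3'-{2-[(triethylsilyl)oxy]propan-2-yl}-3H-spiro[1-benzofuran-2,1'-cyclohexan]-2'-yl]propanoic acid
Conditions: H2 (1 atm), Pd/C, EtOAc, rt
Reagents that add atoms: none
Why: Catalytic hydrogenolysis cleaves the benzyl ether and the benzyl ester in one operation, freeing the phenol needed for dearomatization and the chain acid of the target, while the aryl methyl ester, the tertiary silyl ether and the alkyl aryl ether of the spiro ring are inert.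

**Step 12**
Reactants: 23 3-[(2S,2'R,3'S,6'S)-6-hydroxy-5-(methoxycarbonyl)-2',4,6',7-tetramethyl-3'-{2-[(triethylsilyl)oxy]propan-2-yl}-3H-spiro[1-benzofuran-2,1'-cyclohexan]-2'-yl]propanoic acid; 24 chloroform
Product: 25 3-[(2S,2'R,3'S,6'S)-3a-(dichloromethyl)-5-(methoxycarbonyl)-2',4,6',7-tetramethyl-6-oxo-3'-{2-[(triethylsilyl)oxy]propan-2-yl}-3a,6-dihydro-3H-spiro[1-benzofuran-2,1'-cyclohexan]-2'-yl]propanoic acid (both C3a epimers)
Conditions: CHCl3, 4 M aq. NaOH, BnEt3NCl (cat.), 0 °C → rt; then aq. NaH2PO4 to pH 4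
Reagents that add atoms: chloroform 24, ClC(Cl)Cl
Why: In this abnormal Reimer–Tiemann reaction dichlorocarbene is captured by the ring-fusion carbon para to the phenoxide oxygen (also ortho to the ring ether oxygen), and because that carbon is fully substituted the adduct cannot rearomatize and stays as the cross-conjugated 4-(dichloromethyl)dienone; the new quaternary centre is an inconsequential epimer mixture because step 13 flattens it again.

**Step 13**
Reactants: 25 3-[(2S,2'R,3'S,6'S)-3a-(dichloromethyl)-5-(methoxycarbonyl)-2',4,6',7-tetramethyl-6-oxo-3'-{2-[(triethylsilyl)oxy]propan-2-yl}-3a,6-dihydro-3H-spiro[1-benzofuran-2,1'-cyclohexan]-2'-yl]propanoic acid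
Product: 26 3-[(2S,2'R,3'S,6'S)-6-(methoxycarbonyl)-2',5,6',8-tetramethyl-7-oxo-3'-{2-[(triethylsilyl)oxy]propan-2-yl}-3,7-dihydrospiro[cyclohepta[b]furan-2,1'-cyclohexan]-2'-yl]propanoic acid
Conditions: Bu3SnH, AIBN (cat.), i-Pr2NEt, PhMe, 85 °C; KF work-up
Reagents that add atoms: none
Why: In this tin-hydride radical ring expansion of a 4-(dichloromethyl)cyclohexadienone, chlorine abstraction gives an α-chloroalkyl radical that closes 3-exo-trig onto the methyl-bearing carbon of the ester-substituted enone (leaving the radical between ketone and ester), the cyclopropane opens to the seven-membered ring, and loss of the second chlorine (as HCl, taken up by the amine) gives the tropone with the new CH between the fusion carbon and the methyl-bearing carbon.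

**Step 14**
Reactants: 26 3-[(2S,2'R,3'S,6'S)-6-(methoxycarbonyl)-2',5,6',8-tetramethyl-7-oxo-3'-{2-[(triethylsilyl)oxy]propan-2-yl}-3,7-dihydrospiro[cyclohepta[b]furan-2,1'-cyclohexan]-2'-yl]propanoic acid
Product: 27 3-[(2S,2'R,3'S,6'S)-3'-(2-hydroxypropan-2-yl)-6-(methoxycarbonyl)-2',5,6',8-tetramethyl-7-oxo-3,7-dihydrospiro[cyclohepta[b]furan-2,1'-cyclohexan]-2'-yl]propanoic acid (CNP0448476.1)
Conditions: HF·pyridine, pyridine, THF, 0 °C → rt
Reagents that add atoms: none
Why: Fluoride cleavage of the tertiary triethylsilyl ether under buffered, weakly acidic conditions should neither ionize the tertiary alcohol nor touch the tropone methyl ester, and no ester hydrolysis is needed because the chain acid is already free.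

**Compound list**
1 | 2-methylcyclopent-2-en-1-one | CC1=CCCC1=O | starting material
2 | isopropenylmagnesium bromide | C=C(C)[Mg]Br | starting material
3 | benzyl acrylate | C=CC(=O)OCc1ccccc1 | starting material
4 | bromomagnesium (3R)-2-methyl-3-(prop-1-en-2-yl)cyclopent-1-en-1-olate (not isolated) | CC1=C(O[Mg]Br)CC[C@@H]1C(C)=C | intermediate
5 | benzyl 3-[(1R,5R)-1-methyl-2-oxo-5-(prop-1-en-2-yl)cyclopentyl]propanoate | O=C1CC[C@H](C(C)=C)[C@@]1(C)CCC(=O)OCc2ccccc2 | intermediate
6 | dioxygen | O=O | starting material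
7 | benzyl 3-[(1R,2S)-2-(2-hydroxypropan-2-yl)-1-methyl-5-oxocyclopentyl]propanoate | O=C1CC[C@H](C(C)(C)O)[C@@]1(C)CCC(=O)OCc2ccccc2 | intermediate
8 | triethylsilyl trifluoromethanesulfonate | CC[Si](CC)(CC)OS(=O)(=O)C(F)(F)F | starting material
9 | benzyl 3-[(1R,5S)-1-methyl-2-oxo-5-{2-[(triethylsilyl)oxy]propan-2-yl}cyclopentyl]propanoate | O=C1CC[C@H](C(C)(C)O[Si](CC)(CC)CC)[C@@]1(C)CCC(=O)OCc2ccccc2 | intermediate
10 | ethynylmagnesium bromide | C#C[Mg]Br | starting material
11 | benzyl 3-[(1R,2S,5S)-2-ethynyl-2-hydroxy-1-methyl-5-{2-[(triethylsilyl)oxy]propan-2-yl}cyclopentyl]propanoate | C#C[C@@]1(O)CC[C@H](C(C)(C)O[Si](CC)(CC)CC)[C@@]1(C)CCC(=O)OCc2ccccc2 | intermediate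
12 | methyl atrarate (methyl 2,4-dihydroxy-3,6-dimethylbenzoate) | COC(=O)c1c(C)cc(O)c(C)c1O | starting material
13 | N-iodosuccinimide | O=C1CCC(=O)N1I | starting material
14 | methyl 2,4-dihydroxy-5-iodo-3,6-dimethylbenzoate | COC(=O)c1c(C)c(I)c(O)c(C)c1O | intermediate
15 | methyl 5-{[(1R,2R,3S)-2-[3-(benzyloxy)-3-oxopropyl]-1-hydroxy-2-methyl-3-{2-[(triethylsilyl)oxy]propan-2-yl}cyclopentyl]ethynyl}-2,4-dihydroxy-3,6-dimethylbenzoate (not isolated) | COC(=O)c1c(C)c(C#C[C@@]2(O)CC[C@H](C(C)(C)O[Si](CC)(CC)CC)[C@@]2(C)CCC(=O)OCc3ccccc3)c(O)c(C)c1O | intermediate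
16 | methyl 2-[(1R,2R,3S)-2-[3-(benzyloxy)-3-oxopropyl]-1-hydroxy-2-methyl-3-{2-[(triethylsilyl)oxy]propan-2-yl}cyclopentyl]-6-hydroxy-4,7-dimethyl-1-benzofuran-5-carboxylate | COC(=O)c1c(C)c2cc(oc2c(C)c1O)[C@@]3(O)CC[C@H](C(C)(C)O[Si](CC)(CC)CC)[C@@]3(C)CCC(=O)OCc4ccccc4 | intermediate
17 | benzyl bromide | BrCc1ccccc1 | starting material
18 | methyl 6-(benzyloxy)-2-[(1R,2R,3S)-2-[3-(benzyloxy)-3-oxopropyl]-1-hydroxy-2-methyl-3-{2-[(triethylsilyl)oxy]propan-2-yl}cyclopentyl]-4,7-dimethyl-1-benzofuran-5-carboxylate (key-step precursor) | COC(=O)c1c(C)c2cc(oc2c(C)c1OCc3ccccc3)[C@@]4(O)CC[C@H](C(C)(C)O[Si](CC)(CC)CC)[C@@]4(C)CCC(=O)OCc5ccccc5 | intermediate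
19 | methyl (2R,2'R,3'S)-6-(benzyloxy)-2'-[3-(benzyloxy)-3-oxopropyl]-2',4,7-trimethyl-6'-oxo-3'-{2-[(triethylsilyl)oxy]propan-2-yl}-3H-spiro[1-benzofuran-2,1'-cyclohexane]-5-carboxylate (key-step product) | COC(=O)c1c(C)c2c(c(C)c1OCc3ccccc3)O[C@@]4(C2)C(=O)CC[C@H](C(C)(C)O[Si](CC)(CC)CC)[C@@]4(C)CCC(=O)OCc5ccccc5 | intermediate
20 | methyltriphenylphosphonium bromide | C[P+](c1ccccc1)(c1ccccc1)c1ccccc1.[Br-] | starting material
21 | methyl (2S,2'R,3'S)-6-(benzyloxy)-2'-[3-(benzyloxy)-3-oxopropyl]-2',4,7-trimethyl-6'-methylidene-3'-{2-[(triethylsilyl)oxy]propan-2-yl}-3H-spiro[1-benzofuran-2,1'-cyclohexane]-5-carboxylate | COC(=O)c1c(C)c2c(c(C)c1OCc3ccccc3)O[C@@]4(C2)C(=C)CC[C@H](C(C)(C)O[Si](CC)(CC)CC)[C@@]4(C)CCC(=O)OCc5ccccc5 | intermediate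
22 | methyl (2S,2'R,3'S,6'S)-6-(benzyloxy)-2'-[3-(benzyloxy)-3-oxopropyl]-2',4,6',7-tetramethyl-3'-{2-[(triethylsilyl)oxy]propan-2-yl}-3H-spiro[1-benzofuran-2,1'-cyclohexane]-5-carboxylate | COC(=O)c1c(C)c2c(c(C)c1OCc3ccccc3)O[C@@]4(C2)[C@@H](C)CC[C@H](C(C)(C)O[Si](CC)(CC)CC)[C@@]4(C)CCC(=O)OCc5ccccc5 | intermediate
23 | 3-[(2S,2'R,3'S,6'S)-6-hydroxy-5-(methoxycarbonyl)-2',4,6',7-tetramethyl-3'-{2-[(triethylsilyl)oxy]propan-2-yl}-3H-spiro[1-benzofuran-2,1'-cyclohexan]-2'-yl]propanoic acid | COC(=O)c1c(C)c2c(c(C)c1O)O[C@@]3(C2)[C@@H](C)CC[C@H](C(C)(C)O[Si](CC)(CC)CC)[C@@]3(C)CCC(=O)O | intermediate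
24 | chloroform | ClC(Cl)Cl | starting material
25 | 3-[(2S,2'R,3'S,6'S)-3a-(dichloromethyl)-5-(methoxycarbonyl)-2',4,6',7-tetramethyl-6-oxo-3'-{2-[(triethylsilyl)oxy]propan-2-yl}-3a,6-dihydro-3H-spiro[1-benzofuran-2,1'-cyclohexan]-2'-yl]propanoic acid (C3a epimers) | COC(=O)C1=C(C)C2(C(Cl)Cl)C(=C(C)C1=O)O[C@@]3(C2)[C@@H](C)CC[C@H](C(C)(C)O[Si](CC)(CC)CC)[C@@]3(C)CCC(=O)O | intermediate
26 | 3-[(2S,2'R,3'S,6'S)-6-(methoxycarbonyl)-2',5,6',8-tetramethyl-7-oxo-3'-{2-[(triethylsilyl)oxy]propan-2-yl}-3,7-dihydrospiro[cyclohepta[b]furan-2,1'-cyclohexan]-2'-yl]propanoic acid | COC(=O)c1c(C)cc2c(c(C)c1=O)O[C@@]3(C2)[C@@H](C)CC[C@H](C(C)(C)O[Si](CC)(CC)CC)[C@@]3(C)CCC(=O)O | intermediate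
27 | 3-[(2S,2'R,3'S,6'S)-3'-(2-hydroxypropan-2-yl)-6-(methoxycarbonyl)-2',5,6',8-tetramethyl-7-oxo-3,7-dihydrospiro[cyclohepta[b]furan-2,1'-cyclohexan]-2'-yl]propanoic acid (CNP0448476.1) | COC(=O)c1c(C)cc2c(c(C)c1=O)O[C@@]1(C2)[C@@H](C)CC[C@H](C(C)(C)O)[C@@]1(C)CCC(=O)O | target

**Totals.** Total step count: 14. Longest linear sequence: 13 steps (steps 1–4 and 6–14; step 5 is the one-step side branch).

**Three steps most likely to fail**

1. Step 8 (key step). The ester-deactivated benzofuran may be protonated at C3 more slowly than the acid strips water from the tertiary heteroaryl carbinol or removes the silyl group, and the quaternary carbon may add to the wrong face of the oxocarbenium ion. The fallback sets out from 18 and comes back at 19. The same 1,2-shift is triggered by electrophilic bromine instead of a proton (NBS, NaHCO3, MeCN, −20 °C), which attacks C3 directly under non-acidic conditions and should give methyl (2R,3R,2'R,3'S)-6-(benzyloxy)-2'-[3-(benzyloxy)-3-oxopropyl]-3-bromo-2',4,7-trimethyl-6'-oxo-3'-{2-[(triethylsilyl)oxy]propan-2-yl}-3H-spiro[1-benzofuran-2,1'-cyclohexane]-5-carboxylate F1. Bromine ends trans to the migrated carbon, and the bulkier CHBr edge should prefer the equatorial site even more strongly. Radical debromination at high hydride concentration (Bu3SnH, Et3B/air, PhMe, 0 °C) then returns to 19.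

2. Step 12. The carbene may be consumed by water or by the carboxylate before it reaches the para carbon, and the sodium-paired phenoxide may steer it to the ortho carbons (poor site selectivity). The fallback sets out from 23 and comes back at 26. The acid is masked (Me3SiCHN2, PhMe/MeOH, 0 °C) as methyl (2S,2'R,3'S,6'S)-6-hydroxy-2'-(3-methoxy-3-oxopropyl)-2',4,6',7-tetramethyl-3'-{2-[(triethylsilyl)oxy]propan-2-yl}-3H-spiro[1-benzofuran-2,1'-cyclohexane]-5-carboxylate F2. Its phenoxide is then dearomatized as a lipophilic ion pair in a single organic phase (powdered KOH, 18-crown-6, CHCl3, 0 °C), which should favour para attack, giving the 3a-(dichloromethyl) dienone diester F3. Bu3SnH, AIBN and i-Pr2NEt (PhMe, 85 °C) should give the tropone diester F4, methyl (2S,2'R,3'S,6'S)-2'-(3-methoxy-3-oxopropyl)-2',5,6',8-tetramethyl-7-oxo-3'-{2-[(triethylsilyl)oxy]propan-2-yl}-3,7-dihydrospiro[cyclohepta[b]furan-2,1'-cyclohexane]-6-carboxylate. Me3SnOH (ClCH2CH2Cl, 70 °C) then cleaves only the unhindered chain ester and returns to 26.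

3. Step 6. The hindered, electron-rich iodide may undergo slow oxidative addition, so that the precious alkyne dimerizes oxidatively or the sequence stalls at the alkynylphenol. The fallback sets out from 14 and 9 and comes back at 18, joining the fragments by carbonyl addition instead of cross-coupling. Iodide 14 is coupled and cyclized with an excess of cheap ethynyltrimethylsilane (Pd(PPh3)2Cl2, CuI, Et3N, DMF, 65 °C) to methyl 6-hydroxy-4,7-dimethyl-2-(trimethylsilyl)-1-benzofuran-5-carboxylate F5. Desilylation (Bu4NF, THF) gives methyl 6-hydroxy-4,7-dimethyl-1-benzofuran-5-carboxylate F6, and benzylation (BnBr, K2CO3, DMF) gives methyl 6-(benzyloxy)-4,7-dimethyl-1-benzofuran-5-carboxylate F7. Magnesiation at C2 with TMPMgCl·LiCl (THF, 0 °C) gives [6-(benzyloxy)-5-(methoxycarbonyl)-4,7-dimethyl-1-benzofuran-2-yl]magnesium chloride F8, which adds to ketone 9 in the presence of LaCl3·2LiCl (−20 °C) from the face opposite the silyloxypropyl group to give 18.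

**Further compounds**
F1 | step 8 | methyl (2R,3R,2'R,3'S)-6-(benzyloxy)-2'-[3-(benzyloxy)-3-oxopropyl]-3-bromo-2',4,7-trimethyl-6'-oxo-3'-{2-[(triethylsilyl)oxy]propan-2-yl}-3H-spiro[1-benzofuran-2,1'-cyclohexane]-5-carboxylate | COC(=O)c1c(C)c2c(c(C)c1OCc3ccccc3)O[C@@]4([C@@H]2Br)C(=O)CC[C@H](C(C)(C)O[Si](CC)(CC)CC)[C@@]4(C)CCC(=O)OCc5ccccc5
F2 | step 12 | methyl (2S,2'R,3'S,6'S)-6-hydroxy-2'-(3-methoxy-3-oxopropyl)-2',4,6',7-tetramethyl-3'-{2-[(triethylsilyl)oxy]propan-2-yl}-3H-spiro[1-benzofuran-2,1'-cyclohexane]-5-carboxylate | COC(=O)c1c(C)c2c(c(C)c1O)O[C@@]3(C2)[C@@H](C)CC[C@H](C(C)(C)O[Si](CC)(CC)CC)[C@@]3(C)CCC(=O)OC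
F3 | step 12 | methyl (2S,2'R,3'S,6'S)-3a-(dichloromethyl)-2'-(3-methoxy-3-oxopropyl)-2',4,6',7-tetramethyl-6-oxo-3'-{2-[(triethylsilyl)oxy]propan-2-yl}-3a,6-dihydro-3H-spiro[1-benzofuran-2,1'-cyclohexane]-5-carboxylate (C3a epimers) | COC(=O)C1=C(C)C2(C(Cl)Cl)C(=C(C)C1=O)O[C@@]3(C2)[C@@H](C)CC[C@H](C(C)(C)O[Si](CC)(CC)CC)[C@@]3(C)CCC(=O)OC
F4 | step 12 | methyl (2S,2'R,3'S,6'S)-2'-(3-methoxy-3-oxopropyl)-2',5,6',8-tetramethyl-7-oxo-3'-{2-[(triethylsilyl)oxy]propan-2-yl}-3,7-dihydrospiro[cyclohepta[b]furan-2,1'-cyclohexane]-6-carboxylate | COC(=O)c1c(C)cc2c(c(C)c1=O)O[C@@]3(C2)[C@@H](C)CC[C@H](C(C)(C)O[Si](CC)(CC)CC)[C@@]3(C)CCC(=O)OC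
F5 | step 6 | methyl 6-hydroxy-4,7-dimethyl-2-(trimethylsilyl)-1-benzofuran-5-carboxylate | COC(=O)c1c(C)c2cc(oc2c(C)c1O)[Si](C)(C)C
F6 | step 6 | methyl 6-hydroxy-4,7-dimethyl-1-benzofuran-5-carboxylate | COC(=O)c1c(C)c2ccoc2c(C)c1O
F7 | step 6 | methyl 6-(benzyloxy)-4,7-dimethyl-1-benzofuran-5-carboxylate | COC(=O)c1c(C)c2ccoc2c(C)c1OCc3ccccc3
F8 | step 6 | [6-(benzyloxy)-5-(methoxycarbonyl)-4,7-dimethyl-1-benzofuran-2-yl]magnesium chloride | COC(=O)c1c(C)c2cc(oc2c(C)c1OCc3ccccc3)[Mg]Cl
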